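## Analysis of the target

The target is a para-terphenyl whose central benzene ring (C1'–C6') is fully substituted: 4-hydroxyphenyl rings at C1' and C4', benzoate esters at C2' and C3', and free hydroxyl groups at C5' and C6'. There is no stereocentre, and the para-substituted outer rings create no isolable rotamers, so the problem is one of constitution only. A mirror plane through the midpoints of C2'–C3' and C5'–C6' makes the two aryl-bearing halves identical. The sensitive groups are the electron-rich 3,6-diaryl ortho-dihydroxy unit, which air and oxidants turn into an ortho-quinone, and the aryl benzoates, which base and nucleophiles cleave. The difficulty is that the ring is hexasubstituted and crowded, and that its four ring oxygens must be divided into two ortho pairs (one acylated, one free) while the two outer phenols also stay free. Any intermediate that shows all four ring oxygens as hydroxyl groups, or as a quinone or hydroquinone with its para-related pairs, loses that distinction. The strategy rests on reading C1'–C2' and C4'–C3' as two aryl–C≡C–O units whose oxygens sit on neighbouring ring carbons, so that a single silicon atom can bridge them. C5'–C6' is then a two-carbon unit carrying a different heteroatom, boron, that is later turned into oxygen.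

## Retrosynthetic reasoning

**From 15 to 14.** The last bonds cut are the two benzylic C–O bonds of the outer-ring ethers. Hydrogenolysis leaves aryl benzoates and the ortho-dihydroxy unit untouched. Keeping the outer phenols capped until the end means they are never present during acylation.

**From 14 to 13.** The C5'–O and C6'–O bonds are traced back to C–B bonds. Boron is inert to acylation and is converted to oxygen with retention of position. The second oxygen pair therefore does not exist until the first pair already carries its benzoates, and no selective acylation among four hydroxyl groups is ever needed.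

**From 13 to 11 and 12, and from 11 to 10.** The two ester C–O bonds are cut to the diol 11 and benzoyl chloride 12. The diol is traced to the cyclic silylene 10 by cutting the two Si–O bonds. In 10 the silylene is the only group that a fluoride source removes, so the C2'/C3' oxygen pair is released alone. Silicon marks one ortho pair and boron marks the other.

**From 10 to 8 and 9.** This is the central disconnection. It cuts C2'–C3', C4'–C5' and C6'–C1', which takes the central ring apart into three alkynes along its symmetry. Cutting the aryl–ring bonds instead would demand a ready-made tetraoxygenated arene that is already differentiated, which is the hard part of the target. In 8 the two identical ynol-ether halves are joined through their oxygens by one silicon atom. Their coupling is then intramolecular and necessarily joins the two oxygen-bearing carbons, which places the aryl groups para. The third alkyne, 9, is symmetrical and brings the two boron atoms. The forward reaction has to favour the cross-trimer over self-trimerisation of either partner, tolerate ynol silyl ethers, and close a crowded ring. It is run with a cobalt source that is active below room temperature, because ynol silyl ethers do not withstand the heating that the usual carbonyl precatalyst requires.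

**From 8 to 7 and 5, and from 7 back to 4 through 6.** The two Si–O bonds are cut to two molecules of the lithium ynolate 7 and one molecule of the dichlorosilane 5. The ynolate is traced through the dibromoenolate 6 to the isolated dibromomethyl ketone 4 by reversing a 1,2-aryl shift of a carbenoid. The ynolate is generated from the isolated ketone 4 and not directly from ester 1. Direct generation would leave one equivalent of the methoxide expelled from 1 in the flask, and that alkoxide would compete for the bifunctional silane and give mixed silyl ethers.

**From 4 to 1 and 2.** The bond between the carbonyl carbon and the dibromomethyl carbon is cut. This leads to methyl 4-(benzyloxy)benzoate 1, which already carries the protected outer ring, and dibromomethane 2. The forward step is a single addition of the lithiated form of 2 to the ester carbonyl. It stops after one addition because the product is held as the tetrahedral adduct 3 until a cold acidic quench releases the ketone.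

## Alternatives that were turned down

Alternative 1: The two outer rings are dissected instead of the central one. Each is cut at C3''–C4'' and C5''–C6''. This leads back to 5,6-bis(benzyloxy)-4,7-di(buta-1,3-dien-2-yl)-2,2-dimethyl-1,3-benzodioxole A1 and two molecules of 2-ethynyl-4,4,5,5-tetramethyl-1,3,2-dioxaborolane A2.
- Forward key step: a cobalt-catalysed (4+2) cycloaddition of each diene arm with A2 would give 5,6-bis(benzyloxy)-2,2-dimethyl-4,7-bis[4-(pinacolatoboryl)cyclohexa-1,4-dien-1-yl]-1,3-benzodioxole A3, with boron para to the central ring. Dehydrogenation and C–B oxidation would then give the two phenol rings.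
- For it: this cycloaddition type is established for 2-substituted dienes and alkynylboronates, with dependable para regiochemistry. On precedent it is stronger than the key step chosen here. The acetal/benzyl ether pattern of A1 differentiates the two oxygen pairs as cleanly as silicon and boron do.
- Against it: the effort goes into the two rings that any 4-oxygenated phenyl building block supplies for nothing. A1 already contains the hexasubstituted, differentiated central ring. Its diene arms must be attached at exactly the positions where an aryl group could be coupled directly. The crowded 2-aryl dienes are prone to polymerise. After the cycloaddition come aromatisation, oxidation of boron, capping of the new phenols, acetal removal, benzoylation and deprotection.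
- Comparison: the chosen route builds the central ring and both differentiated heteroatom pairs in one step and reaches the target in seven steps. It pays for this with a key step that has no direct precedent.

Alternative 2: The central ring is cut at C3'–C4' and C5'–C6'. This leads to 3-[4-(benzyloxy)phenyl]-4-methoxycyclobut-3-ene-1,2-dione A4 and the ynol ether 1-(benzyloxy)-4-(ethoxyethynyl)benzene A6.
- Forward key step: stoichiometric ClCo(PPh3)3 A5 (monovalent cobalt) would insert into the bond between the two carbonyl carbons of A4. Alkyne A6 would then insert, and reductive elimination would close 2,5-bis[4-(benzyloxy)phenyl]-3-ethoxy-6-methoxy-1,4-benzoquinone A7.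
- For it: the ring-forming chemistry is known for cyclobutenediones and alkynes. Like the chosen route it is convergent and makes the crowded ring from small pieces.
- Against it: the insertion of an unsymmetrical alkyne has to be regioselective to put the aryl groups para, and nothing in A4 or A6 secures that. Cobalt is used in stoichiometric amount. The decisive point is the oxygen pattern of A7. Its carbonyl oxygens are para to each other and so are its two ether oxygens. Each ortho pair therefore consists of one carbonyl oxygen and one alkoxy oxygen, and the two pairs differ only as methyl versus ethyl ether, which cannot be cleaved selectively.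
- Comparison: A7 has the carbon skeleton but not the ortho-pair differentiation the target needs. The silicon tether supplies that differentiation by construction, and it fixes the para relationship of the aryl groups without relying on insertion selectivity.

Alternative 3: The ring is cut at C1'–C2' and C4'–C5' into two molecules of an arylpyruvic thioester, S-ethyl 3-[4-(benzyloxy)phenyl]-2-oxopropanethioate A8.
- Forward key step: under soft-enolisation conditions each benzylic carbon would be acylated by the thioester carbonyl of the other molecule. This closes the ring as 2,5-bis[4-(benzyloxy)phenyl]-3,6-dihydroxy-1,4-benzoquinone A9.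
- For it: the route follows the biogenesis of this compound class, is the shortest way to the carbon skeleton, and needs no transition metal. In step count to the ring it beats the chosen route.
- Against it: the head-to-tail double acylation competes with aldol self-condensation of the keto group. More seriously, A9 and its reduced form carry four ring oxygens that are equivalent or interconvert by tautomerism. Dibenzoylation of the reduced form would give ortho, meta-type and para diesters without control, and the free ortho-dihydroxy unit would have to be carried through that mixture.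
- Comparison: the chosen route is longer to the ring but never passes through a symmetric tetraoxygenated intermediate. The four oxygens enter already sorted into a silicon pair and a boron pair.

Key step: step 3

Remark: the target has no stereogenic element. The only stereogenic carbon in the route is that of the transient adduct 3, which is formed as a racemate and disappears on collapse, so no descriptors are needed. Bpin stands for the 4,4,5,5-tetramethyl-1,3,2-dioxaborolan-2-yl group and Cp for the cyclopentadienyl ligand.

## Route

Step 1
Reactants: 1 methyl 4-(benzyloxy)benzoate; 2 dibromomethane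
Product: 4 1-[4-(benzyloxy)phenyl]-2,2-dibromoethan-1-one, via lithium hemiketal alkoxide 3 (not isolated)
Conditions: 2 (1.4 equiv), lithium 2,2,6,6-tetramethylpiperidide (1.3 equiv), THF, −78 °C; then 1, −78 °C, 30 min; AcOH (3 equiv) in THF at −78 °C, then → rt
Reagents that add atoms: dibromomethane (compound 2), BrCBr
Why: This is the addition of dibromomethyllithium to an ester carbonyl, the first stage of the Kowalski ester homologation and a known way to dibromomethyl ketones: tetrahedral adduct 3 should persist at −78 °C, so the ketone is released only by the cold acidic quench, when no carbenoid is left to add a second time. Adduct 3 has one stereogenic carbon, is formed as a racemate and loses it on collapse to 4. Isolating 4 removes the methanol and the amine, which would otherwise compete for the silicon electrophile in step 2.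

Step 2
Reactants: 4 1-[4-(benzyloxy)phenyl]-2,2-dibromoethan-1-one (2 equiv); 5 dichlorodi(propan-2-yl)silane (1 equiv)
Product: 8 bis({[4-(benzyloxy)phenyl]ethynyl}oxy)di(propan-2-yl)silane, via lithium dibromoenolate 6 (not isolated), via lithium arylynolate 7 (not isolated)
Conditions: 4 (2 equiv), LiN(SiMe3)2 (2.1 equiv), THF, −78 °C; t-BuLi (4 equiv), −78 → 0 °C; then 5 (1 equiv) added slowly, −78 → 0 °C; pentane, filtration under argon, short plug of Et3N-deactivated silica
Reagents that add atoms: dichlorodi(propan-2-yl)silane (compound 5), CC(C)[Si](Cl)(Cl)C(C)C
Why: This is the Kowalski ynolate synthesis followed by O-silylation, run on two molecules of 4 for each molecule of 5: deprotonation gives enolate 6, bromine–lithium exchange gives an alpha-bromo carbenoid whose 1,2-aryl shift (Fritsch–Buttenberg–Wiechell type) should deliver ynolate 7, and the second equivalent of t-BuLi per ketone destroys the tert-butyl bromide. Ynolates are silylated on oxygen by hindered silyl chlorides, and because the silane is added to the ynolate, each silicon meets an excess of 7 and both chlorides should be displaced. No alkoxide is present, so silicon can only pick up ynolate oxygen.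

Step 3
Reactants: 8 bis({[4-(benzyloxy)phenyl]ethynyl}oxy)di(propan-2-yl)silane; 9 bis(pinacolatoboryl)acetylene
Product: 10 4,7-bis[4-(benzyloxy)phenyl]-2,2-di(propan-2-yl)-5,6-bis(4,4,5,5-tetramethyl-1,3,2-dioxaborolan-2-yl)-1,3,2-benzodioxasilole
Conditions: CpCo(C2H4)2 (20 mol%), 9 (3 equiv), THF, −20 → 40 °C, 8 added by syringe pump, argon
Reagents that add atoms: bis(pinacolatoboryl)acetylene (compound 9), CC1(C)OB(C#CB2OC(C)(C)C(C)(C)O2)OC1(C)C
Why: Proposed new method: CpCo(C2H4)2 sheds ethylene below room temperature and the CpCo fragment binds both alkynes of 8; oxidative coupling joins the two oxygen-bearing carbons (C2'–C3') to a cobaltacyclopentadiene whose cobalt-bound carbons carry the aryl groups, the electron-poor diborylalkyne 9 then coordinates and inserts (C4'–C5'), and reductive elimination (C6'–C1') releases the arene and returns monovalent cobalt. The closest known reaction type is the cobalt-mediated (2+2+2) cycloaddition of carbon-tethered 1,6-diynes with alkynylboronates; what is new is an O–Si–O tether made of two ynol silyl ethers. The five-membered dioxasilole ring closes in the oxidative coupling, as the five-membered ring of a 1,6-diyne does (three-atom tether, the long Si–O bonds offset by the short C–O bonds), and the benzene ring closes in the final reductive elimination of the formal (2+2+2). No stereocentre is formed. The step needs cross-trimerisation over self-trimerisation: the tether makes the diyne coupling intramolecular, slow addition of 8 to an excess of 9 keeps free diyne scarce, 9 is too hindered to trimerise quickly on its own, and the electron-rich metallacycle is matched with the electron-poor alkyne. Regiochemistry is not at issue, because the tether forces the two C–O carbons to bond (aryl groups para) and 9 is symmetrical. The low-temperature cobalt source is chosen because ynol silyl ethers are prone to a 1,3-silyl shift to silylketenes on heating, which rules out the usual CpCo(CO)2 in boiling toluene or xylene under irradiation.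

Step 4
Reactants: 10 4,7-bis[4-(benzyloxy)phenyl]-2,2-di(propan-2-yl)-5,6-bis(4,4,5,5-tetramethyl-1,3,2-dioxaborolan-2-yl)-1,3,2-benzodioxasilole
Product: 11 3,6-bis[4-(benzyloxy)phenyl]-4,5-bis(4,4,5,5-tetramethyl-1,3,2-dioxaborolan-2-yl)benzene-1,2-diol
Conditions: Bu4NF (2.2 equiv), AcOH (2.5 equiv), THF, 0 °C, argon; used at once
Reagents that add atoms: none
Why: This is fluoride-induced Si–O cleavage of a strained five-membered aryl silylene. Acetic acid buffers the medium so that each phenoxide is protonated at once and fluoride is kept from forming boron ate complexes; the pinacol boronates and benzyl ethers should not be touched.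

Step 5
Reactants: 11 3,6-bis[4-(benzyloxy)phenyl]-4,5-bis(4,4,5,5-tetramethyl-1,3,2-dioxaborolan-2-yl)benzene-1,2-diol; 12 benzoyl chloride
Product: 13 3,6-bis[4-(benzyloxy)phenyl]-4,5-bis(4,4,5,5-tetramethyl-1,3,2-dioxaborolan-2-yl)-1,2-phenylene dibenzoate
Conditions: 12 (3 equiv), Et3N, DMAP (cat.), CH2Cl2, 0 °C → rt
Reagents that add atoms: benzoyl chloride (compound 12), O=C(Cl)c1ccccc1
Why: This is nucleophile-catalysed O-acylation of both phenols. The only hydroxyl groups present are those at C2' and C3', so the benzoates are placed without any selectivity problem while the other oxygen pair is still masked as C–B.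

Step 6
Reactants: 13 3,6-bis[4-(benzyloxy)phenyl]-4,5-bis(4,4,5,5-tetramethyl-1,3,2-dioxaborolan-2-yl)-1,2-phenylene dibenzoate
Product: 14 3,6-bis[4-(benzyloxy)phenyl]-4,5-dihydroxy-1,2-phenylene dibenzoate
Conditions: KHSO5 (2.2 equiv, as 2KHSO5·KHSO4·K2SO4), acetone/H2O, 0 °C, short contact; aq. Na2S2O4 quench, argon
Reagents that add atoms: potassium peroxymonosulfate (KHSO5), [K+].OOS(=O)(=O)[O-]
Why: This is the oxidation of arylboronic esters by peroxymonosulfate: the peroxide adds to boron, the aryl group migrates from boron to oxygen at the same ring carbon, and the borate hydrolyses to the phenol. The acidic, non-nucleophilic medium spares the aryl benzoates, and the reductive quench removes excess oxidant before the new ortho-dihydroxy unit is over-oxidised.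

Step 7
Reactants: 14 3,6-bis[4-(benzyloxy)phenyl]-4,5-dihydroxy-1,2-phenylene dibenzoate
Product: 15 4,5-dihydroxy-3,6-bis(4-hydroxyphenyl)-1,2-phenylene dibenzoate (target, CNP0216579.0)
Conditions: H2 (1 atm), 10% Pd/C, EtOAc/THF, rt; filtration and concentration under argon
Reagents that add atoms: none
Why: This is hydrogenolysis of aryl benzyl ethers on palladium. Aryl benzoates, the ortho-dihydroxy unit and the arene rings are inert under one atmosphere of hydrogen at room temperature, and the neutral aprotic solvent avoids transesterification.

## Compound list

1 | methyl 4-(benzyloxy)benzoate | COC(=O)c1ccc(OCc2ccccc2)cc1 | starting material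
2 | dibromomethane | BrCBr | starting material
3 | lithium 1-[4-(benzyloxy)phenyl]-2,2-dibromo-1-methoxyethan-1-olate (racemic) | [Li+].[O-]C(OC)(C(Br)Br)c1ccc(OCc2ccccc2)cc1 | intermediate (not isolated)
4 | 1-[4-(benzyloxy)phenyl]-2,2-dibromoethan-1-one | O=C(C(Br)Br)c1ccc(OCc2ccccc2)cc1 | intermediate
5 | dichlorodi(propan-2-yl)silane | CC(C)[Si](Cl)(Cl)C(C)C | starting material
6 | lithium 1-[4-(benzyloxy)phenyl]-2,2-dibromoethen-1-olate | [Li+].[O-]C(=C(Br)Br)c1ccc(OCc2ccccc2)cc1 | intermediate (not isolated)
7 | lithium 2-[4-(benzyloxy)phenyl]ethyn-1-olate | [Li+].[O-]C#Cc1ccc(OCc2ccccc2)cc1 | intermediate (not isolated)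
8 | bis({[4-(benzyloxy)phenyl]ethynyl}oxy)di(propan-2-yl)silane | CC(C)[Si](OC#Cc1ccc(OCc2ccccc2)cc1)(OC#Cc1ccc(OCc2ccccc2)cc1)C(C)C | intermediate
9 | bis(pinacolatoboryl)acetylene [1,2-bis(4,4,5,5-tetramethyl-1,3,2-dioxaborolan-2-yl)ethyne] | CC1(C)OB(C#CB2OC(C)(C)C(C)(C)O2)OC1(C)C | starting material
10 | 4,7-bis[4-(benzyloxy)phenyl]-2,2-di(propan-2-yl)-5,6-bis(4,4,5,5-tetramethyl-1,3,2-dioxaborolan-2-yl)-1,3,2-benzodioxasilole | CC(C)[Si]1(C(C)C)Oc2c(O1)c(-c3ccc(OCc4ccccc4)cc3)c(B3OC(C)(C)C(C)(C)O3)c(B3OC(C)(C)C(C)(C)O3)c2-c2ccc(OCc3ccccc3)cc2 | intermediate
11 | 3,6-bis[4-(benzyloxy)phenyl]-4,5-bis(4,4,5,5-tetramethyl-1,3,2-dioxaborolan-2-yl)benzene-1,2-diol | Oc1c(O)c(-c2ccc(OCc3ccccc3)cc2)c(B2OC(C)(C)C(C)(C)O2)c(B2OC(C)(C)C(C)(C)O2)c1-c1ccc(OCc2ccccc2)cc1 | intermediate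
12 | benzoyl chloride | O=C(Cl)c1ccccc1 | starting material
13 | 3,6-bis[4-(benzyloxy)phenyl]-4,5-bis(4,4,5,5-tetramethyl-1,3,2-dioxaborolan-2-yl)-1,2-phenylene dibenzoate | O=C(Oc1c(OC(=O)c2ccccc2)c(-c2ccc(OCc3ccccc3)cc2)c(B2OC(C)(C)C(C)(C)O2)c(B2OC(C)(C)C(C)(C)O2)c1-c1ccc(OCc2ccccc2)cc1)c1ccccc1 | intermediate
14 | 3,6-bis[4-(benzyloxy)phenyl]-4,5-dihydroxy-1,2-phenylene dibenzoate | O=C(Oc1c(OC(=O)c2ccccc2)c(-c2ccc(OCc3ccccc3)cc2)c(O)c(O)c1-c1ccc(OCc2ccccc2)cc1)c1ccccc1 | intermediate
15 | 4,5-dihydroxy-3,6-bis(4-hydroxyphenyl)-1,2-phenylene dibenzoate | O=C(Oc1c(OC(=O)c2ccccc2)c(-c2ccc(O)cc2)c(O)c(O)c1-c1ccc(O)cc1)c1ccccc1 | target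

## Step count and least certain steps

Total step count: 7. Longest linear sequence: 7 steps (from 1; compounds 2, 5, 9 and 12 are bought).

**Step 3 (key step, the proposed new method).**
- What may go wrong: the ynol ether units may isomerise to silylketenes before they are coupled. The diyne may oligomerise at cobalt. The bulky diborylalkyne may fail to insert into a metallacycle that already carries two aryl groups, since a hexasubstituted ring is being closed.
- Fallback (known chemistry only): the cyclotrimerisation is given up and the terphenyl is assembled by double Suzuki–Miyaura coupling on a core in which a methylene acetal plays the part of silicon. It sets out from benzoyl chloride 12, the one compound of the route it keeps, and from commercial sesamol F1. Ortho-hydroxylation of F1 (2-iodoxybenzoic acid, then Na2S2O4) should give 1,3-benzodioxole-5,6-diol F2. Benzoylation with 12 (pyridine) gives 1,3-benzodioxole-5,6-diyl dibenzoate F3. Bromination at the only two free ring positions (Br2, AcOH) gives 4,7-dibromo-1,3-benzodioxole-5,6-diyl dibenzoate F4. Coupling with [4-(benzyloxy)phenyl]boronic acid F5 (Pd(OAc)2, SPhos, K3PO4, toluene, 100 °C) gives 4,7-bis[4-(benzyloxy)phenyl]-1,3-benzodioxole-5,6-diyl dibenzoate F6. Any benzoate lost to the base is put back with 12, which is harmless because the other oxygen pair is locked in the acetal. BCl3 with pentamethylbenzene in CH2Cl2 (−78 → 0 °C) then cleaves the methylene acetal and both benzyl ethers, and the sequence comes back to the route at 15.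

**Step 2.**
- What may go wrong: silylation of the ynolate at carbon instead of oxygen, or a silyl shift of the product to a silylketene (both easier for a di-isopropylsilyl than for a tri-isopropylsilyl group). The second substitution at silicon may be incomplete, and the bis(ynol ether) may hydrolyse on isolation.
- Fallback: a bulkier, triflate-activated silicon is used. It sets out from ynolate 7, which is treated at −78 °C with di-tert-butylsilyl bis(trifluoromethanesulfonate) F7 to give bis({[4-(benzyloxy)phenyl]ethynyl}oxy)di-tert-butylsilane F8. Cyclotrimerisation of F8 with 9 under the conditions of step 3 gives 4,7-bis[4-(benzyloxy)phenyl]-2,2-di-tert-butyl-5,6-bis(4,4,5,5-tetramethyl-1,3,2-dioxaborolan-2-yl)-1,3,2-benzodioxasilole F9. Cleavage with HF·pyridine in THF brings the sequence back to the route at 11.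

**Step 4.**
- What may go wrong: fluoride may attack boron, and the electron-rich ring may undergo protodeboronation once it carries free phenoxide. The liberated ortho-dihydroxy unit may be oxidised by air.
- Fallback: the free diol is avoided altogether by exchanging silicon for acyl directly. It sets out from 10, which is treated with benzoyl fluoride F10 (2.5 equiv) and catalytic Bu4NF in THF. Each phenoxide released from silicon is acylated at once and regenerates fluoride, and the sequence comes back to the route at 13.

**Step 6.**
- What may go wrong: oxidation may be slow at the two mutually ortho, doubly flanked boron atoms. Prolonged contact with the oxidant may over-oxidise the new ortho-dihydroxy unit to the ortho-quinone, which as a vinylogous anhydride would then shed benzoate.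
- Fallback: the boron ligand is changed before oxidation, so that a smaller and faster-reacting boron species is oxidised. It sets out from 13, which with KHF2 in MeOH/H2O gives dipotassium {3,6-bis[4-(benzyloxy)phenyl]-4,5-bis(benzoyloxy)-1,2-phenylene}bis(trifluoroborate) F11. Brief treatment of F11 with KHSO5 in acetone/H2O at 0 °C and a Na2S2O4 quench bring the sequence back to the route at 14.

## Further compounds

F1 | step 3 | sesamol (1,3-benzodioxol-5-ol) | Oc1ccc2OCOc2c1
F2 | step 3 | 1,3-benzodioxole-5,6-diol | Oc1cc2OCOc2cc1O
F3 | step 3 | 1,3-benzodioxole-5,6-diyl dibenzoate | O=C(Oc1cc2OCOc2cc1OC(=O)c1ccccc1)c1ccccc1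
F4 | step 3 | 4,7-dibromo-1,3-benzodioxole-5,6-diyl dibenzoate | O=C(Oc1c(Br)c2OCOc2c(Br)c1OC(=O)c1ccccc1)c1ccccc1
F5 | step 3 | [4-(benzyloxy)phenyl]boronic acid | OB(O)c1ccc(OCc2ccccc2)cc1
F6 | step 3 | 4,7-bis[4-(benzyloxy)phenyl]-1,3-benzodioxole-5,6-diyl dibenzoate | O=C(Oc1c(OC(=O)c2ccccc2)c(-c2ccc(OCc3ccccc3)cc2)c2OCOc2c1-c1ccc(OCc2ccccc2)cc1)c1ccccc1
F7 | step 2 | di-tert-butylsilyl bis(trifluoromethanesulfonate) | CC(C)(C)[Si](OS(=O)(=O)C(F)(F)F)(OS(=O)(=O)C(F)(F)F)C(C)(C)C
F8 | step 2 | bis({[4-(benzyloxy)phenyl]ethynyl}oxy)di-tert-butylsilane | CC(C)(C)[Si](OC#Cc1ccc(OCc2ccccc2)cc1)(OC#Cc1ccc(OCc2ccccc2)cc1)C(C)(C)C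
F9 | step 2 | 4,7-bis[4-(benzyloxy)phenyl]-2,2-di-tert-butyl-5,6-bis(4,4,5,5-tetramethyl-1,3,2-dioxaborolan-2-yl)-1,3,2-benzodioxasilole | CC(C)(C)[Si]1(C(C)(C)C)Oc2c(O1)c(-c3ccc(OCc4ccccc4)cc3)c(B3OC(C)(C)C(C)(C)O3)c(B3OC(C)(C)C(C)(C)O3)c2-c2ccc(OCc3ccccc3)cc2
F10 | step 4 | benzoyl fluoride | O=C(F)c1ccccc1
F11 | step 6 | dipotassium {3,6-bis[4-(benzyloxy)phenyl]-4,5-bis(benzoyloxy)-1,2-phenylene}bis(trifluoroborate) | [K+].[K+].O=C(Oc1c(OC(=O)c2ccccc2)c(-c2ccc(OCc3ccccc3)cc2)c([B-](F)(F)F)c([B-](F)(F)F)c1-c1ccc(OCc2ccccc2)cc1)c1ccccc1
A1 | alternative 1 | 5,6-bis(benzyloxy)-4,7-di(buta-1,3-dien-2-yl)-2,2-dimethyl-1,3-benzodioxole | CC1(C)Oc2c(O1)c(C(=C)C=C)c(OCc1ccccc1)c(OCc1ccccc1)c2C(=C)C=C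
A2 | alternative 1 | 2-ethynyl-4,4,5,5-tetramethyl-1,3,2-dioxaborolane | C#CB1OC(C)(C)C(C)(C)O1
A3 | alternative 1 | 5,6-bis(benzyloxy)-2,2-dimethyl-4,7-bis[4-(pinacolatoboryl)cyclohexa-1,4-dien-1-yl]-1,3-benzodioxole | CC1(C)Oc2c(O1)c(C1=CCC(B3OC(C)(C)C(C)(C)O3)=CC1)c(OCc1ccccc1)c(OCc1ccccc1)c2C1=CCC(B2OC(C)(C)C(C)(C)O2)=CC1
A4 | alternative 2 | 3-[4-(benzyloxy)phenyl]-4-methoxycyclobut-3-ene-1,2-dione | COC1=C(c2ccc(OCc3ccccc3)cc2)C(=O)C1=O
A5 | alternative 2 | chlorotris(triphenylphosphine)cobalt, ClCo(PPh3)3 | Cl[Co-3]([P+](c1ccccc1)(c1ccccc1)c1ccccc1)([P+](c1ccccc1)(c1ccccc1)c1ccccc1)[P+](c1ccccc1)(c1ccccc1)c1ccccc1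
A6 | alternative 2 | 1-(benzyloxy)-4-(ethoxyethynyl)benzene | CCOC#Cc1ccc(OCc2ccccc2)cc1
A7 | alternative 2 | 2,5-bis[4-(benzyloxy)phenyl]-3-ethoxy-6-methoxy-1,4-benzoquinone | CCOC1=C(c2ccc(OCc3ccccc3)cc2)C(=O)C(OC)=C(c2ccc(OCc3ccccc3)cc2)C1=O
A8 | alternative 3 | S-ethyl 3-[4-(benzyloxy)phenyl]-2-oxopropanethioate | CCSC(=O)C(=O)Cc1ccc(OCc2ccccc2)cc1
A9 | alternative 3 | 2,5-bis[4-(benzyloxy)phenyl]-3,6-dihydroxy-1,4-benzoquinone | O=C1C(O)=C(c2ccc(OCc3ccccc3)cc2)C(=O)C(O)=C1c1ccc(OCc2ccccc2)cc1
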